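**Assumption:** enantiopure (R)-(−)-lavandulol is purchased; bicyclic compounds carry PPAP numbering (C1 benzoyl bridgehead, C2–C4 enone bridge, C5 prenyl bridgehead, C6–C8 with C8 = CMe2, C9 bridging ketone), in which the target is (1R,5S,7S) with the C7 side chain endo (syn to the C2–C4 bridge).

## Retrosynthetic overview

1. Target ⇐ its bicyclic 4-O-silyl/2-oxo isomer by O-methylation at the C2 carbonyl and loss of silicon from O4. This places the methoxy group next to the benzoyl bridgehead.
2. Ring B (C1, C9, C5–C8) is closed last through the C1–C8 bond: a tertiary chloride is ionised by silver and captured by a silyl dienol ether at the benzoyl-bearing carbon.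
3. C5–C6 bond (key step): alkylative dearomatization of a C2v-symmetric 4-O-silyl-3,5-diprenyl-2,6-dihydroxybenzophenone with an enantiopure primary triflate/tertiary chloride bis-electrophile. Ring A is the original benzene ring.
4. The arene comes from phloroglucinol, benzoyl chloride and prenyl bromide. The bis-electrophile comes from (R)-lavandulol, which supplies C7; SeO2 sets the (E)-allylic oxygen and a hydrogen-atom-transfer hydrochlorination sets the tertiary chloride.

## Route

Step 1
Reactants: 1 phloroglucinol; 2 benzoyl chloride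
Product: 3 2,4,6-trihydroxybenzophenone
Conditions: AlCl3 (3.5 equiv), PhNO2, 60 °C; aq. HCl work-up
Reagents that add atoms: none
Why: Friedel–Crafts C-acylation of the most electron-rich benzene available stops at the mono-ketone because the acyl group deactivates the ring; no stereocentre is formed.

Step 2
Reactants: 3 2,4,6-trihydroxybenzophenone; 4 prenyl bromide (2 equiv)
Product: 5 clusiaphenone B
Conditions: KOH (3 equiv), H2O, 0 °C → rt
Reagents that add atoms: none
Why: C-prenylation of the acylphloroglucinol polyanion in water, where hydrogen bonding to oxygen suppresses O-alkylation, fills both free ring carbons; the product is achiral.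

Step 3
Reactants: 5 clusiaphenone B
Product: 6 2,6-dihydroxy-3,5-bis(3-methylbut-2-enyl)-4-(triisopropylsilyloxy)benzophenone
Conditions: (i-Pr)3SiOSO2CF3 (1.05 equiv), 2,6-lutidine, CH2Cl2, −78 → −40 °C
Reagents that add atoms: triisopropylsilyl triflate, CC(C)[Si](OS(=O)(=O)C(F)(F)F)(C(C)C)C(C)C
Why: O-silylation picks the most acidic, non-chelated para hydroxyl, giving a C2v-symmetric arene whose O4 is locked as a robust silyl ether; no stereocentre.

Step 4
Reactants: 7 (R)-lavandulol
Product: 8 tert-butyl(dimethyl){[(2R)-5-methyl-2-(prop-1-en-2-yl)hex-4-enyl]oxy}silane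
Conditions: t-BuMe2SiCl (1.1 equiv), imidazole, DMF, rt
Reagents that add atoms: tert-butyldimethylsilyl chloride, CC(C)(C)[Si](C)(C)Cl
Why: standard silyl protection of the primary alcohol keeps it apart from the allylic alcohol made next; the stereocentre is untouched.

Step 5
Reactants: 8 silyl ether of (R)-lavandulol
Product: 9 (2E,5R)-5-[(tert-butyldimethylsilyloxy)methyl]-2,6-dimethylhepta-2,6-dien-1-ol
Conditions: SeO2 (0.5 equiv), t-BuOOH (5.5 M in decane, 2.5 equiv), salicylic acid (10 mol%), CH2Cl2, 0 °C → rt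
Reagents that add atoms: tert-butyl hydroperoxide, CC(C)(C)OO
Why: Sharpless-type SeO2 allylic oxidation (ene reaction then [2,3]-shift) hydroxylates the E-methyl group of the more nucleophilic trisubstituted alkene, so the (E)-allylic alcohol forms while the isopropenyl group and the stereocentre stay intact.

Step 6
Reactants: 9 (E)-allylic alcohol
Product: 11 (2E,5R)-5-(hydroxymethyl)-2,6-dimethylhepta-2,6-dien-1-yl acetate, via silyl ether acetate 10 (not isolated)
Conditions: Ac2O, pyridine, DMAP (5 mol%), CH2Cl2, 0 °C → rt; MeOH quench; then HF·pyridine, THF, 0 °C → rt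
Reagents that add atoms: acetic anhydride, CC(=O)OC(C)=O
Why: acylation of the only free hydroxyl followed by fluoride desilylation in the same flask leaves the acetate on the allylic oxygen and frees the primary alcohol; no stereocentre is affected.

Step 7
Reactants: 11 hydroxy acetate
Product: 12 (2E,5S)-6-chloro-5-(hydroxymethyl)-2,6-dimethylhept-2-en-1-yl acetate
Conditions: Co(BF4)2·6H2O (6 mol%, divalent cobalt), potassium N-(3,5-di-tert-butylsalicylidene)-2,2-diphenylglycinate (6 mol%), TsCl (1.2 equiv), PhSiH3 (1.0 equiv), t-BuOOH (0.3 equiv), EtOH, rt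
Reagents that add atoms: p-toluenesulfonyl chloride, Cc1ccc(S(=O)(=O)Cl)cc1
Why: cobalt-hydride hydrogen-atom-transfer hydrochlorination (Markovnikov) engages the 1,1-disubstituted alkene far faster than the trisubstituted allylic-acetate alkene and the tertiary radical takes chlorine from TsCl; the neighbouring stereocentre is not involved (the descriptor changes to S only through CIP priorities).

Step 8
Reactants: 12 chloro alcohol
Product: 13 (2E,5S)-6-chloro-2,6-dimethyl-5-[(trifluoromethylsulfonyloxy)methyl]hept-2-en-1-yl acetate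
Conditions: (CF3SO2)2O (1.1 equiv), 2,6-lutidine (1.3 equiv), CH2Cl2, −78 °C; used at once
Reagents that add atoms: triflic anhydride, O=S(=O)(OS(=O)(=O)C(F)(F)F)C(F)(F)F
Why: O-sulfonylation of the only hydroxyl gives a 1,3-bis-electrophile with a primary triflate for SN2 attack and a tertiary chloride held in reserve as a cation source.

Step 9
Reactants: 6 symmetric silyl-protected arene; 13 triflate
Product: 14 (6S)-6-[(2S,4E)-6-acetoxy-2-(2-chloropropan-2-yl)-5-methylhex-4-enyl]-2-benzoyl-3-hydroxy-4,6-bis(3-methylbut-2-enyl)-5-(triisopropylsilyloxy)cyclohexa-2,4-dien-1-one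
Conditions: LiN(SiMe3)2 (2.1 equiv), PhMe–THF (10:1), −78 → 0 °C; then 13, −78 → −20 °C; aq. NH4Cl
Reagents that add atoms: none
Why: alkylative dearomatization (SN2 C-alkylation of a lithium phenoxide aggregate) at one of the two equivalent prenyl-bearing carbons breaks both the aromaticity and the symmetry of 6, the benzoyl-bearing carbon being the least nucleophilic and tight Li–O pairing in toluene disfavouring O-alkylation; C7 comes unchanged from 13 and the new quaternary centre (ring C6 = PPAP C5) is set by 1,2-induction, the bulky CMe2Cl arm turning away from the O4-silyl flank toward the lithium phenoxide side, which for the (S)-electrophile exposes the face giving the (6S) product.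

Step 10
Reactants: 14 dearomatized chloride
Product: 16 (1S,5S,7S)-7-[(E)-4-acetoxy-3-methylbut-2-enyl]-1-benzoyl-8,8-dimethyl-3,5-bis(3-methylbut-2-enyl)-4-(triisopropylsilyloxy)bicyclo[3.3.1]non-3-ene-2,9-dione, via trimethylsilyl enol ether 15 (not isolated)
Conditions: Me3SiOSO2CF3 (1.1 equiv), 2,6-di-tert-butylpyridine (2.5 equiv), CH2Cl2, −78 °C; then AgOSO2CF3 (1.2 equiv), −78 → −30 °C
Reagents that add atoms: none
Why: Proposed new method: silylation turns the enolised β-triketone into a 1,3-bis(silyloxy)diene whose nucleophilic terminus is the benzoyl-bearing C1, silver then abstracts chloride and the tertiary C8 cation, held over C1 by its three-atom tether, is captured there in a six-membered ring closure (closest known: Lewis-acid α-tert-alkylation of silyl enol ethers by tertiary halides, and cationic cyclisations of dearomatised acylphloroglucinols to bicyclo[3.3.1]nonanes), while C3 is the hindered internal diene carbon kept unreactive by the O4-silyl lock so the type A bicycle results; loss of Me3Si gives the C2 ketone, the C1 configuration is fixed by the bridge, and the preset C5/C7 pair forces the side chain endo through a boat-like ring B with the substituent pseudo-equatorial (the C1 descriptor reads S here only because C2 is a ketone).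

Step 11
Reactants: 16 bicyclic vinylogous silyl ester
Product: 18 (1R,5S,7S)-7-[(E)-4-acetoxy-3-methylbut-2-enyl]-1-benzoyl-2-methoxy-8,8-dimethyl-3,5-bis(3-methylbut-2-enyl)bicyclo[3.3.1]non-2-ene-4,9-dione, via methoxy oxocarbenium triflate 17 (not isolated)
Conditions: MeOSO2CF3 (1.5 equiv), CH2Cl2, 0 °C → rt; then CsF (3 equiv), MeCN, 0 °C
Reagents that add atoms: methyl triflate, COS(=O)(=O)C(F)(F)F
Why: Meerwein-type O-methylation of the vinylogous-ester carbonyl at C2 gives a 2-methoxy-4-silyloxy allyl cation from which fluoride removes silicon, so the enone is transposed and the methoxy group can only end up on C2 beside the benzoyl bridgehead; no stereocentre is touched.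

## Compound list

1 | phloroglucinol (benzene-1,3,5-triol) | Oc1cc(O)cc(O)c1 | starting material
2 | benzoyl chloride | O=C(Cl)c1ccccc1 | starting material
3 | 2,4,6-trihydroxybenzophenone | O=C(c1ccccc1)c1c(O)cc(O)cc1O | intermediate
4 | prenyl bromide (1-bromo-3-methylbut-2-ene) | CC(C)=CCBr | starting material
5 | clusiaphenone B, 2,4,6-trihydroxy-3,5-bis(3-methylbut-2-enyl)benzophenone | O=C(c1ccccc1)c1c(O)c(CC=C(C)C)c(O)c(CC=C(C)C)c1O | intermediate
6 | 2,6-dihydroxy-3,5-bis(3-methylbut-2-enyl)-4-(triisopropylsilyloxy)benzophenone | O=C(c1ccccc1)c1c(O)c(CC=C(C)C)c(O[Si](C(C)C)(C(C)C)C(C)C)c(CC=C(C)C)c1O | intermediate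
7 | (R)-lavandulol, (2R)-5-methyl-2-(prop-1-en-2-yl)hex-4-en-1-ol | OC[C@H](CC=C(C)C)C(C)=C | starting material
8 | tert-butyl(dimethyl){[(2R)-5-methyl-2-(prop-1-en-2-yl)hex-4-enyl]oxy}silane | CC(C)(C)[Si](C)(C)OC[C@H](CC=C(C)C)C(C)=C | intermediate
9 | (2E,5R)-5-[(tert-butyldimethylsilyloxy)methyl]-2,6-dimethylhepta-2,6-dien-1-ol | CC(C)(C)[Si](C)(C)OC[C@H](C/C=C(\C)CO)C(C)=C | intermediate
10 | (2E,5R)-5-[(tert-butyldimethylsilyloxy)methyl]-2,6-dimethylhepta-2,6-dien-1-yl acetate | CC(C)(C)[Si](C)(C)OC[C@H](C/C=C(\C)COC(C)=O)C(C)=C | intermediate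
11 | (2E,5R)-5-(hydroxymethyl)-2,6-dimethylhepta-2,6-dien-1-yl acetate | OC[C@H](C/C=C(\C)COC(C)=O)C(C)=C | intermediate
12 | (2E,5S)-6-chloro-5-(hydroxymethyl)-2,6-dimethylhept-2-en-1-yl acetate | OC[C@H](C/C=C(\C)COC(C)=O)C(C)(C)Cl | intermediate
13 | (2E,5S)-6-chloro-2,6-dimethyl-5-[(trifluoromethylsulfonyloxy)methyl]hept-2-en-1-yl acetate | O=S(=O)(OC[C@H](C/C=C(\C)COC(C)=O)C(C)(C)Cl)C(F)(F)F | intermediate
14 | (6S)-6-[(2S,4E)-6-acetoxy-2-(2-chloropropan-2-yl)-5-methylhex-4-enyl]-2-benzoyl-3-hydroxy-4,6-bis(3-methylbut-2-enyl)-5-(triisopropylsilyloxy)cyclohexa-2,4-dien-1-one (ring C6 = PPAP C5, side-chain C2 = PPAP C7) | OC1=C(C(=O)c2ccccc2)C(=O)[C@@](CC=C(C)C)(C[C@H](C/C=C(\C)COC(C)=O)C(C)(C)Cl)C(O[Si](C(C)C)(C(C)C)C(C)C)=C1CC=C(C)C | intermediate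
15 | 3-O-trimethylsilyl enol ether of 14 (1,3-bis(silyloxy)diene) | C[Si](C)(C)OC1=C(C(=O)c2ccccc2)C(=O)[C@@](CC=C(C)C)(C[C@H](C/C=C(\C)COC(C)=O)C(C)(C)Cl)C(O[Si](C(C)C)(C(C)C)C(C)C)=C1CC=C(C)C | intermediate
16 | (1S,5S,7S)-7-[(E)-4-acetoxy-3-methylbut-2-enyl]-1-benzoyl-8,8-dimethyl-3,5-bis(3-methylbut-2-enyl)-4-(triisopropylsilyloxy)bicyclo[3.3.1]non-3-ene-2,9-dione (same spatial arrangement as the target) | O=C1C(CC=C(C)C)=C(O[Si](C(C)C)(C(C)C)C(C)C)[C@]2(CC=C(C)C)C[C@H](C/C=C(\C)COC(C)=O)C(C)(C)[C@@]1(C(=O)c1ccccc1)C2=O | intermediate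
17 | 2-methoxy-4-(triisopropylsilyl)oxocarbenium triflate derived from 16 | COC1=C(CC=C(C)C)C(=[O+][Si](C(C)C)(C(C)C)C(C)C)[C@]2(CC=C(C)C)C[C@H](C/C=C(\C)COC(C)=O)C(C)(C)[C@@]1(C(=O)c1ccccc1)C2=O.[O-]S(=O)(=O)C(F)(F)F | intermediate
18 | (1R,5S,7S)-7-[(E)-4-acetoxy-3-methylbut-2-enyl]-1-benzoyl-2-methoxy-8,8-dimethyl-3,5-bis(3-methylbut-2-enyl)bicyclo[3.3.1]non-2-ene-4,9-dione (CNP0256662.1) | COC1=C(CC=C(C)C)C(=O)[C@]2(CC=C(C)C)C[C@H](C/C=C(\C)COC(C)=O)C(C)(C)[C@@]1(C(=O)c1ccccc1)C2=O | target

## Step count and risks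

Total steps: 11. Longest linear sequence: 8 (7 → 8 → 9 → 11 → 12 → 13 → 14 → 16 → 18, steps 4–11).

Steps most likely to fail:

**Step 9 (dearomatizing alkylation).** The risks are O-alkylation and weak or reversed facial bias at C5. The fallback sets out from 6 and 13 and comes back at 16. It gives up on induction at this stage: the coupling is run without regard to facial selectivity and delivers 14 together with its C5 epimer F1. The unseparated pair is put through the step 10 protocol. There the (6R)-epimer F1 passes through its trimethylsilyl enol ether F2 and closes through a chair-like transition state to the 7-exo bicycle F3. F3 and 16 are diastereomers with different ring B conformations and are separated on silica, so stereochemical purity comes from divergent ring closure instead of from the alkylation. The route resumes at 16.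

**Step 10 (ring closure at the benzoyl-bearing carbon).** The risks are capture of the cation at oxygen or at C3. The fallback sets out from 14 and comes back at 16, and replaces direct C-capture by an O-capture/1,3-shift relay. Compound 14 is treated with AgOSO2CF3 and 2,6-di-tert-butylpyridine without prior silylation, so the cation is trapped at O9 to give the pyran enol ether F4, which is isolated. Me2AlCl (CH2Cl2, −78 → 0 °C) then ionises its tertiary C8–O bond and the aluminium enolate recombines at C1 (Lewis-acid 1,3 O-to-C rearrangement), giving 16.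

**Step 11 (methylative transposition).** The risk is that the hindered C2 carbonyl resists methylation. The fallback sets out from 16 and comes back at 18. HF·pyridine (THF, 0 °C) removes the silyl group to give the enolised β-diketone F5. Me3SiCHN2 in MeOH–PhMe then methylates both enol oxygens, giving 18 and its 4-O-methyl regioisomer F6, which are separated by chromatography.

Further compounds
F1 | step 9 | (6R)-epimer of 14 (C5 epimer, PPAP numbering) | OC1=C(C(=O)c2ccccc2)C(=O)[C@](CC=C(C)C)(C[C@H](C/C=C(\C)COC(C)=O)C(C)(C)Cl)C(O[Si](C(C)C)(C(C)C)C(C)C)=C1CC=C(C)C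
F2 | step 9 | trimethylsilyl enol ether of F1 | C[Si](C)(C)OC1=C(C(=O)c2ccccc2)C(=O)[C@](CC=C(C)C)(C[C@H](C/C=C(\C)COC(C)=O)C(C)(C)Cl)C(O[Si](C(C)C)(C(C)C)C(C)C)=C1CC=C(C)C
F3 | step 9 | (1R,5R,7S)-diastereomer of 16 (C7 side chain exo) | O=C1C(CC=C(C)C)=C(O[Si](C(C)C)(C(C)C)C(C)C)[C@@]2(CC=C(C)C)C[C@H](C/C=C(\C)COC(C)=O)C(C)(C)[C@]1(C(=O)c1ccccc1)C2=O
F4 | step 10 | O9-cyclised pyran enol ether isomer of 16 (O9–C8 bond in place of C1–C8, C1=C9 double bond) | O=C1C(CC=C(C)C)=C(O[Si](C(C)C)(C(C)C)C(C)C)[C@]2(CC=C(C)C)C[C@H](C/C=C(\C)COC(C)=O)C(C)(C)OC2=C1C(=O)c1ccccc1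
F5 | step 11 | (1R,5S,7S)-7-[(E)-4-acetoxy-3-methylbut-2-enyl]-1-benzoyl-2-hydroxy-8,8-dimethyl-3,5-bis(3-methylbut-2-enyl)bicyclo[3.3.1]non-2-ene-4,9-dione (O-desmethyl 18, enol form) | OC1=C(CC=C(C)C)C(=O)[C@]2(CC=C(C)C)C[C@H](C/C=C(\C)COC(C)=O)C(C)(C)[C@@]1(C(=O)c1ccccc1)C2=O
F6 | step 11 | (1S,5S,7S)-7-[(E)-4-acetoxy-3-methylbut-2-enyl]-1-benzoyl-4-methoxy-8,8-dimethyl-3,5-bis(3-methylbut-2-enyl)bicyclo[3.3.1]non-3-ene-2,9-dione (4-O-methyl regioisomer of 18) | O=C1C(CC=C(C)C)=C(OC)[C@]2(CC=C(C)C)C[C@H](C/C=C(\C)COC(C)=O)C(C)(C)[C@@]1(C(=O)c1ccccc1)C2=O
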